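The ratio to start from is catalyst, ash over birch: twice, yet ash reads 12.1% at 12.0 h, on the line birch draws.

| setting | birch | ash | flask |
|---|---|---|---|
| solid substrate | 0.55 M | 0.55 M | 0.55 M |
| catalyst | 0.88 mol% | 1.8 mol% | 0.88 mol% |
| remark | the very flask that is asked about, followed so far | run made earlier |  |
| time |  |  | 2.5 d |

| run | time / h | target / % |
|---|---|---|
| birch | 10.0 | 10.1 |
| birch | 20.0 | 20.6 |
| birch | 30.0 | 29.0 |
| birch | 40.0 | 28.5 |
| birch | 50.0 | 29.1 |
| ash | 1.00 | 0 |
| ash | 3.00 | 1.1 |
| ash | 6.00 | 3.6 |
| ash | 8.00 | 7.9 |
| ash | 12.0 | 12.1 |

(each reading ± 1 percentage point)

- beta: at 2.5 d add catalyst, 100% of the amount charged, then wait 5.0 d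
- delta: at 2.5 d take out 90% of the target then present, then wait 5.0 d
- theta: change nothing and wait 5.0 d more

- as a solid, counted per litre of solution: solid substrate
- what is taken out of target is counted as made
- what was read earlier has a scatter of 1 percentage point, one standard deviation
- at the start none of the solid substrate is in solution
- additions bring no volume worth counting

* target, in percent of the solid substrate first charged, at 2.5 d
* which option adds most target ("none" when 2 percentage points or less is all one gets) (beta / delta / theta / none)
* target present, with what was taken out counted in, in percent of the solid substrate first charged, after delta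
* target present, with what was taken out counted in, in percent of the solid substrate first charged, after theta

Birch climbs straight from the origin, 20.6% by 20.0 h, then runs flat at a mean of 28.9%. Ash shows a short lag at first, only 3.6% at 6.00 h. A straight ramp is zero order: the concentration that sets the rate is not falling. I read this as solid feeding the solution at a steady pace, the rate-limiting step. The quantity to carry is the fill time, the plateau divided by the slope of the ramp: 28.0 h. At 12.0 h the ramp gives 12.4%, within the scatter of the ash reading.

The birch flask at 2.5 d lies later than the knee, so I commit to the plateau for now and for theta. Ash ends at 12.0 h, earlier than the first plateau reading of birch at 30.0 h, so it shows nothing of catalyst on the plateau. I read the plateau as a balance, which added catalyst does not shift, so I expect beta to add nothing. Delta takes out 26 percentage points. Regrowth along the ramp needs 25.2 h, less than the wait, and reaches 54.8% if solid remains. If the knee marks the end of the solid, the total is lower. The readings cannot tell which, so I name delta as best and hold that total as a ceiling.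

The forecast gives 29%, delta, 55% after delta and 29% after theta, “with solid still remaining”.

The flask gives 28.3%, 28.3% after theta, a gain of 0 points from beta, and 46.6% after delta, so delta adds 18 points.

    starting material + catalyst ⇌ target + catalyst, rate k1*[starting material]*[catalyst] forward; the back reaction follows from the equilibrium constant (K = 27.0, k = 61.0 L mol⁻¹ h⁻¹)
    target + catalyst ⇌ isomer of the product A + catalyst, rate k2*[catalyst]*[target] forward; the back reaction follows from the equilibrium constant (K = 0.890, k = 360 L mol⁻¹ h⁻¹)
    isomer of the product A ⇌ isomer of the product B (K = 1.80, k = 0.440 h⁻¹)
    isomer of the product B + catalyst ⇌ starting material + catalyst, rate k4*[catalyst]*[isomer of the product B] forward; the back reaction follows from the equilibrium constant (k = 59.0 L mol⁻¹ h⁻¹)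
    solid substrate ⇌ starting material, rate k5*(cs5 - [starting material]) while solid is left; crystals form when [starting material] > cs5 (solubility = 0.200 M, k = 0.110 h⁻¹)

In the birch flask, target passes on to isomer of the product A with a forward half-life of 0.40 h at 12.7 h, shorter than the 2.5 d of the run. At 60.0 h target stands at 28.3% beside 25.2% and 45.4% of the two isomers, with solid substrate at 0%; solid and dissolved together, it had fallen under 2% of its charge by 25.5 h, against the fill time of 28.0 h.

A neighbour of the birch flask, left until 15 h, lies before the knee, so the ramp gives 15.5%. The computed neighbour holds 13.9% of target, with 41.2% still solid.

The readings are calculated on assumed constants; noise was put on by code.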